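The ratio I want sets two rates against each other: the rate at which a flask makes target, and the rate at which its charge of starting material would have to go to be finished in the time.

| setting | Wednesday's | Sunday's | Monday's | blue | green | amber | teal | grey |
|---|---|---|---|---|---|---|---|---|
| starting material | 0.078 M (in portions, 4) | 0.078 M (in portions, 4) | 0.078 M (in portions, 4) | 0.078 M (in portions, 4) | 0.078 M (in portions, 4) | 0.078 M (in portions, 4) | 0.078 M (in portions, 4) | 0.078 M (in portions, 4) |
| partner | 0.078 M | 0.078 M | 0.16 M | 0.0780 M | 0.0780 M | 0.0780 M | 0.0780 M | 0.0780 M |
| initiator | 2.2 mM | 3.5 mM | 1.6 mM | 1.6 mM | 1.6 mM | 1.6 mM | 1.6 mM | 1.6 mM |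
| temperature | 54 °C | 84 °C | 54 °C | 95 °C | 40 °C | 60 °C | 50 °C | 80 °C |
| remark | run made earlier; portions every 2.0 h | run made earlier; portions every 2.0 h | run made earlier; portions every 2.0 h | the portions of starting material follow each other after 2.0 h, the first at the start | the portions of starting material follow each other after 2.0 h, the first at the start | the portions of starting material follow each other after 2.0 h, the first at the start | the portions of starting material follow each other after 2.0 h, the first at the start | the portions of starting material follow each other after 2.0 h, the first at the start |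
| time |  |  |  | 2.0 d | 2.0 d | 2.0 d | 2.0 d | 2.0 d |

Wednesday's run (percent of the starting material charged): time / d: target / % = 0.417: 4.3; 0.625: 5.7; 1.25: 12.1; 2.50: 21.5; 5.00: 35.9

Sunday's run (percent of the starting material charged): time / h: target / % = 2.50: 17.8; 8.00: 42.5; 12.0: 52.4; 20.0: 65.7; 30.0: 72.4

Monday's run (percent of the starting material charged): time / d: target / % = 0.417: 7.3; 0.625: 9.7; 1.25: 20.8; 2.50: 37.0; 5.00: 65.8

(scatter of a reading: 0.5 percentage points)



1. the flasks by amount of target, in percent of the starting material charged, highest first, at 2.0 d (blue / green / amber / teal / grey)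
2. the amount of target, in percent of the starting material charged of the flask you put first, at 2.0 d
3. the amount of target, in percent of the starting material charged of the flask you put last, at 2.0 d

The runs give the first rate. Monday's target at 1.25 d is 1.72 times Wednesday's, and first order in partner with half order in initiator predicts 1.75, so I take that form. In Sunday's run, with two portions in by 2.50 h, target has come at 0.0712 h⁻¹ of the charge. From then to 8.00 h, with the last portion added, it comes at 0.0449 h⁻¹, which is slower. So I treat the rate as zero order in starting material, a reading from one run. At equal initiator, Sunday's early rate is 14.0 times Wednesday's, and I spread that factor evenly, as a logarithm, over the temperature gap.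

My turnover number (a Damköhler number) is the target makeable in the time at the starting rate, over the charge:

at Wednesday's temperature, on these charges: 0.165

green: 0.0482

teal: 0.116

amber: 0.280

grey: 1.63

blue: 6.08

Far below one, I read the number as the share of the charge turned; green has the smallest number, so I expect it last at about 4.82%. Nearer one that reading fails: Sunday's early rate over 12.0 h gives 0.854, yet the reading is 52.4%, and over 30.0 h it gives 2.14, yet the reading is 72.4%. One number is therefore not enough for the hot flasks. I keep its ranking, blue above grey, and expect both near that reading.

The forecast gives grey > blue > amber > teal > green, with 67% and 3.3%, holding blue back “as the initiator dies early”.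

The flask gives blue > grey > amber > teal > green, with 64.4% and 3.92%.

    initiator → 2 initiating radical (k = 7.54 × 10⁻⁶ s⁻¹, Ea = 108 kJ mol⁻¹)
    starting material + initiating radical → capped initiator + first chain carrier (k = 46300 M⁻¹ s⁻¹, Ea = 34.0 kJ mol⁻¹)
    partner + first chain carrier ⇌ target + second chain carrier (K = 7.02, k = 952 M⁻¹ s⁻¹, Ea = 44.0 kJ mol⁻¹, ΔH = −22.0 kJ mol⁻¹)
    starting material + second chain carrier → by-product + first chain carrier (k = 69600 M⁻¹ s⁻¹, Ea = 13.0 kJ mol⁻¹)
    2 first chain carrier → ended chains A (k = 9.00 × 10⁷ M⁻¹ s⁻¹, Ea = 19.0 kJ mol⁻¹)
    2 second chain carrier → ended chains B (k = 6.40 × 10⁸ M⁻¹ s⁻¹, Ea = 12.0 kJ mol⁻¹)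
    2 starting material → homo dimer (k = 1.72 × 10⁻⁵ M⁻¹ s⁻¹, Ea = 73.0 kJ mol⁻¹)
    starting material + target → side product (k = 9.26 × 10⁻⁵ M⁻¹ s⁻¹, Ea = 92.0 kJ mol⁻¹)
    (constants at 80 °C)

Green's 3.92% lies below my 4.82%. The neighbouring flask is green with 0.019 M of starting material. Zero order keeps the molar target and divides by the smaller charge, so the number rises by 4.11 to 19.8%. The neighbour gives 16.2%, which is 4.13 times green's share. In molar terms green holds 3.06 mM of target and the neighbour 3.08 mM.

The numbers in the tables stem from a simulated flask on assumed constants, noise included.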